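**Retrosynthetic overview**

1. Target 28 ← chroman-4-ol 27 ← silyl ether 26. The chromene C3=C4 bond is made last, by dehydration, in the same acid step that removes the two methoxymethyl groups.
2. 26 ← carbene complex 24 by a tethered Dötz benzannulation. The strategy rests on ring A (the hexasubstituted benzene; chroman numbering): its hydroxyl carbon C8 is para to the ester-oxygen carbon C5, the 1,4-dioxygen pattern of a Dötz phenol, and the neighbouring carbons C5 (ester O) and C6 (ether O) are bridged by the carbonyl carbon and the ortho ether carbon of ring B.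
3. 24 ← tetramethylammonium acylchromate 10 + aroyl chloride 23, by O-acylation at −40 °C.
4. 10 ← vinyl iodide 6 (from pyranone 3, made from enone 1 and acetone) + Cr(CO)6 7. 23 ← methyl 2,4,6-trihydroxybenzoate 11 by Claisen prenylation (15), ynol ether synthesis from trichloroethylene 16 (17 → 21) and carboxylate salt 22.
5. Ring order: ring B is bought, ring D (pyran) closes in step 1, ring A and ring C (seven-membered lactone) close together in step 15.

Key step: step 15

**Remarks on the chemistry (assumptions)**

- The pyran unit carries a tert-butyldimethylsilyloxy group at C4 (racemic), so the chromene double bond comes from a dehydration; a quinone dehydrogenation of a plain chroman would not be expected to spare the two prenyl CH2 groups.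
- The carboxyl group beside the ynol ether is never set free as the acid, which would add across the ynol ether; it is handled only as ester, salt or acid chloride.
- The target has no stereocentre; the C4 centre formed in step 3 is racemic and is destroyed in step 17.

**Step 1**
Reactants: 1 (E)-4-methoxybut-3-en-2-one
Product: 3 2,2-dimethyl-2,3-dihydro-4H-pyran-4-one, via aldol adduct 2 (not isolated)
Conditions: LiN(i-Pr)2, THF, −78 °C; acetone, −78 °C; then CF3CO2H, CH2Cl2, 0 °C → rt
Reagents that add atoms: acetone, CC(C)=O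
Why: The kinetic lithium enolate of the vinylogous ester adds to acetone (aldol addition) and acid then closes ring D by 6-endo oxa-Michael addition with loss of methanol, the usual aldol–cyclisation entry to 2,3-dihydro-4H-pyran-4-ones.

**Step 2**
Reactants: 3 2,2-dimethyl-2,3-dihydro-4H-pyran-4-one
Product: 4 5-iodo-2,2-dimethyl-2,3-dihydro-4H-pyran-4-one
Conditions: I2, pyridine, CH2Cl2, 0 °C → rt
Reagents that add atoms: iodine, II
Why: Electrophilic α-iodination of the vinylogous ester at its nucleophilic C5 (iodine/pyridine α-iodoenone protocol), with pyridine removing the C5 proton.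

**Step 3**
Reactants: 4 5-iodo-2,2-dimethyl-2,3-dihydro-4H-pyran-4-one
Product: 5 rac-5-iodo-2,2-dimethyl-3,4-dihydro-2H-pyran-4-ol
Conditions: NaBH4, CeCl3·7H2O, MeOH, −40 °C
Reagents that add atoms: none
Why: Luche reduction should give clean 1,2-reduction of the α-iodo enone to the allylic alcohol; the C4 stereocentre forms as the racemate and is removed in step 17.

**Step 4**
Reactants: 5 rac-5-iodo-2,2-dimethyl-3,4-dihydro-2H-pyran-4-ol
Product: 6 rac-tert-butyl[(5-iodo-2,2-dimethyl-3,4-dihydro-2H-pyran-4-yl)oxy]dimethylsilane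
Conditions: t-BuMe2SiCl, imidazole, DMF, rt
Reagents that add atoms: tert-butyldimethylsilyl chloride, CC(C)(C)[Si](C)(C)Cl
Why: Standard base-mediated silylation of a secondary allylic alcohol, run under basic conditions so that the acid-labile enol ether is untouched.

**Step 5**
Reactants: 6 rac-tert-butyl[(5-iodo-2,2-dimethyl-3,4-dihydro-2H-pyran-4-yl)oxy]dimethylsilane; 7 Cr(CO)6
Product: 10 tetramethylammonium acylchromate of the 4-silyloxy-2,2-dimethyl-3,4-dihydro-2H-pyran-5-yl unit, via vinyllithium 8 (not isolated), via lithium acylchromate 9 (not isolated)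
Conditions: t-BuLi (2 equiv), Et2O, −78 °C; Cr(CO)6, THF, −78 → 0 °C; then Me4NBr, H2O/CH2Cl2
Reagents that add atoms: tetramethylammonium bromide, C[N+](C)(C)C.[Br-]
Why: Iodine–lithium exchange followed by the Fischer route (addition of the alkenyllithium to a CO ligand of Cr(CO)6) gives the acylchromate, isolated as its tetramethylammonium salt by cation metathesis; the β-alkoxyvinyllithium is kept at −78 °C until the carbonyl is present to hold back ring-opening β-elimination.

**Step 6**
Reactants: 11 methyl 2,4,6-trihydroxybenzoate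
Product: 12 methyl 2-hydroxy-4,6-bis(methoxymethoxy)benzoate
Conditions: MeOCH2Cl (2.2 equiv), i-Pr2NEt, CH2Cl2, 0 °C → rt
Reagents that add atoms: chloromethyl methyl ether, COCCl
Why: Williamson-type acetalisation takes the para hydroxyl and one of the two equivalent ortho hydroxyls, after which the last hydroxyl is held back by its hydrogen bond to the ester carbonyl.

**Step 7**
Reactants: 12 methyl 2-hydroxy-4,6-bis(methoxymethoxy)benzoate
Product: 13 methyl 2,4-bis(methoxymethoxy)-6-[(2-methylbut-3-yn-2-yl)oxy]benzoate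
Conditions: 3-chloro-3-methylbut-1-yne, CuCl2·2H2O (cat.), DBU, MeCN, 0 °C → rt
Reagents that add atoms: 3-chloro-3-methylbut-1-yne, CC(C)(Cl)C#C
Why: Copper-catalysed O-propargylation of a phenoxide by a tertiary propargylic chloride (through a copper acetylide/allenylidene) is the standard way to aryl 1,1-dimethylpropargyl ethers, and DBU fully deprotonates the chelated phenol.

**Step 8**
Reactants: 13 methyl 2,4-bis(methoxymethoxy)-6-[(2-methylbut-3-yn-2-yl)oxy]benzoate
Product: 14 methyl 2,4-bis(methoxymethoxy)-6-[(2-methylbut-3-en-2-yl)oxy]benzoate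
Conditions: H2 (1 atm), Pd/CaCO3 poisoned with Pb(OAc)2, quinoline, EtOAc, rt
Reagents that add atoms: none
Why: Lindlar-type semihydrogenation stops a terminal alkyne at the alkene and leaves the arene, ester and acetals alone.

**Step 9**
Reactants: 14 methyl 2,4-bis(methoxymethoxy)-6-[(2-methylbut-3-en-2-yl)oxy]benzoate
Product: 15 methyl 2-hydroxy-4,6-bis(methoxymethoxy)-3-(3-methylbut-2-en-1-yl)benzoate
Conditions: toluene, 110 °C
Reagents that add atoms: none
Why: Aromatic Claisen rearrangement ([3,3]) of the aryl 1,1-dimethylallyl ether delivers a normal prenyl group to C3, the only free ortho carbon, which fixes the prenyl group between the free hydroxyl and a methoxymethoxy group.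

**Step 10**
Reactants: 15 methyl 2-hydroxy-4,6-bis(methoxymethoxy)-3-(3-methylbut-2-en-1-yl)benzoate; 16 trichloroethylene
Product: 17 methyl 2-{[(E)-1,2-dichloroethenyl]oxy}-4,6-bis(methoxymethoxy)-3-(3-methylbut-2-en-1-yl)benzoate
Conditions: K2CO3, DMF, 70 °C
Reagents that add atoms: none
Why: The phenoxide adds anti to dichloroacetylene generated in situ from trichloroethylene, the established synthesis of aryl (E)-1,2-dichlorovinyl ethers, and this small linear electrophile tolerates the hindered phenol.

**Step 11**
Reactants: 17 methyl 2-{[(E)-1,2-dichloroethenyl]oxy}-4,6-bis(methoxymethoxy)-3-(3-methylbut-2-en-1-yl)benzoate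
Product: 18 2-{[(E)-1,2-dichloroethenyl]oxy}-4,6-bis(methoxymethoxy)-3-(3-methylbut-2-en-1-yl)benzoic acid
Conditions: LiOH, THF/MeOH/H2O, 60 °C; then cold 1 M HCl to pH 4
Reagents that add atoms: lithium hydroxide, [Li+].[OH-]
Why: Ester saponification (acyl–oxygen cleavage) is compatible with acetals, the prenyl group and the dichlorovinyl ether, whose vinyl hydrogen has no anti chlorine for a hydroxide-induced elimination.

**Step 12**
Reactants: 18 2-{[(E)-1,2-dichloroethenyl]oxy}-4,6-bis(methoxymethoxy)-3-(3-methylbut-2-en-1-yl)benzoic acid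
Product: 21 prop-2-en-1-yl 4,6-bis(methoxymethoxy)-3-(3-methylbut-2-en-1-yl)-2-[(5-methylhex-4-en-1-yn-1-yl)oxy]benzoate, via dilithio species 19 (not isolated), via lithium carboxylate 20 (not isolated)
Conditions: n-BuLi (3.1 equiv), THF, −78 → −40 °C; DMPU, prenyl bromide (1.05 equiv), −78 → −20 °C; then allyl bromide (3 equiv), −20 °C → rt
Reagents that add atoms: prenyl bromide, CC(C)=CCBr; allyl bromide, C=CCBr
Why: The dichlorovinyl ether to lithium aryloxyacetylide conversion (deprotonation, loss of LiCl, chlorine–lithium exchange) runs with the carboxyl masked as its unreactive lithium salt, the acetylide is C-alkylated first by the limiting prenyl bromide (SN2) and the carboxylate is then O-alkylated by allyl bromide, so a free acid never meets the ynol ether.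

**Step 13**
Reactants: 21 prop-2-en-1-yl 4,6-bis(methoxymethoxy)-3-(3-methylbut-2-en-1-yl)-2-[(5-methylhex-4-en-1-yn-1-yl)oxy]benzoate
Product: 22 potassium 4,6-bis(methoxymethoxy)-3-(3-methylbut-2-en-1-yl)-2-[(5-methylhex-4-en-1-yn-1-yl)oxy]benzoate
Conditions: Pd(PPh3)4 (5 mol %), potassium 2-ethylhexanoate (0.98 equiv), EtOAc/CH2Cl2, rt
Reagents that add atoms: potassium 2-ethylhexanoate, CCCCC(CC)C(=O)[O-].[K+]
Why: Tsuji–Trost deallylation (oxidative addition of zerovalent palladium to the allyl ester, capture of the π-allyl by 2-ethylhexanoate) releases the carboxylate as its potassium salt under neutral, proton-free conditions.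

**Step 14**
Reactants: 22 potassium 4,6-bis(methoxymethoxy)-3-(3-methylbut-2-en-1-yl)-2-[(5-methylhex-4-en-1-yn-1-yl)oxy]benzoate
Product: 23 4,6-bis(methoxymethoxy)-3-(3-methylbut-2-en-1-yl)-2-[(5-methylhex-4-en-1-yn-1-yl)oxy]benzoyl chloride
Conditions: (COCl)2 (1.0 equiv), CH2Cl2, −20 → 0 °C; filtered cold under argon, used at once
Reagents that add atoms: oxalyl chloride, ClC(=O)C(=O)Cl
Why: A carboxylate salt and oxalyl chloride give the acid chloride with only CO, CO2 and KCl beside it (no HCl), which spares the ynol ether and the acetals; the chloride is kept cold and used at once because the ortho acetal oxygen or the ynol ether could attack it on standing.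

**Step 15**
Reactants: 10 tetramethylammonium acylchromate of the 4-silyloxy-2,2-dimethyl-3,4-dihydro-2H-pyran-5-yl unit; 23 4,6-bis(methoxymethoxy)-3-(3-methylbut-2-en-1-yl)-2-[(5-methylhex-4-en-1-yn-1-yl)oxy]benzoyl chloride
Product: 26 rac-4-(tert-butyldimethylsilyloxy)chroman depsidone with both ring B hydroxyls as methoxymethyl ethers (the 3,4-dihydro-4-silyloxy form of the target), via acyloxycarbene complex 24 (not isolated), via tricarbonylchromium arene complex 25 (not isolated)
Conditions: CH2Cl2, −40 °C, 1 h; diluted to 0.005 M, −40 → 25 °C, 12 h; then air, MeCN, rt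
Reagents that add atoms: none
Why: Proposed new method: O-acylation of the acylchromate by the aroyl chloride gives the acyloxy(alkenyl)carbene complex 24, which on warming loses one CO, binds the tethered ynol ether and inserts it into the Cr=C bond so that the oxygen-bearing alkyne carbon bonds to the carbene carbon; CO then inserts at the new prenyl-bearing carbene carbon to give a chromium-bound dienylketene, which closes by 6π-electrocyclisation onto C6 of the dihydropyran and tautomerises to the phenol. The closest known reactions are the intramolecular Dötz benzannulation of alkenyl(alkoxy)carbene complexes whose alkyne is tethered through the carbene oxygen, and the low-temperature formation of acyloxycarbene complexes from tetramethylammonium acylchromates and acid halides; neither an acyloxycarbene nor an aryl ynol ether has been shown to benzannulate. Ring C (seven-membered) closes in the alkyne insertion, by C–C bond formation between the carbene carbon and the proximal alkyne carbon, with ring B, its carbonyl carbon and the ether oxygen as a five-atom tether; ring A closes in the disrotatory 6π-electrocyclisation that joins the ketene carbon to the enol-ether carbon. No stereocentre is formed, and the C4 silyloxy centre is carried through as the racemate. The step needs one sense of alkyne insertion, and the short rigid tether secures it: bonding of the distal alkyne carbon would put the new carbene carbon and the dihydropyranyl group trans on a ring double bond, from which no benzannulation is possible, whereas the ring formed in the correct insertion holds them cis as the cyclisation requires. The alkenyl carbene favours phenol formation over cyclopentannulation, and the 1,4-relation of alkyne and prenyl alkene rules out cyclopropanation.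

**Step 16**
Reactants: 26 rac-4-(tert-butyldimethylsilyloxy)chroman depsidone with both ring B hydroxyls as methoxymethyl ethers
Product: 27 rac-4-hydroxychroman depsidone with both ring B hydroxyls as methoxymethyl ethers
Conditions: HF·pyridine, pyridine, THF, 0 °C → rt
Reagents that add atoms: none
Why: Buffered fluoride desilylation removes the secondary silyl ether without touching the aryl ester lactone, the acetals or the prenyl groups.

**Step 17**
Reactants: 27 rac-4-hydroxychroman depsidone with both ring B hydroxyls as methoxymethyl ethers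
Product: 28 target depsidone (CNP0263700.0)
Conditions: conc. aq. HCl (to 1 M), i-PrOH/THF, 45 °C
Reagents that add atoms: none
Why: Acid hydrolysis of the two aryl methoxymethyl acetals and E1 dehydration of the benzylic chroman-4-ol (cation stabilised by the pyran oxygen on the ortho carbon) should give the conjugated 2,2-dimethylchromene, the standard chromanol-to-chromene dehydration; acid strength and time are kept low so that the ortho-prenyl phenols do not cyclise.

**Compound list**

1 | (E)-4-methoxybut-3-en-2-one | CO/C=C/C(C)=O | starting material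
2 | (E)-5-hydroxy-1-methoxy-5-methylhex-1-en-3-one (aldol adduct) | CO/C=C/C(=O)CC(C)(C)O | intermediate
3 | 2,2-dimethyl-2,3-dihydro-4H-pyran-4-one | CC1(C)CC(=O)C=CO1 | intermediate
4 | 5-iodo-2,2-dimethyl-2,3-dihydro-4H-pyran-4-one | CC1(C)CC(=O)C(I)=CO1 | intermediate
5 | rac-5-iodo-2,2-dimethyl-3,4-dihydro-2H-pyran-4-ol | CC1(C)CC(O)C(I)=CO1 | intermediate
6 | rac-tert-butyl[(5-iodo-2,2-dimethyl-3,4-dihydro-2H-pyran-4-yl)oxy]dimethylsilane | CC1(C)CC(O[Si](C)(C)C(C)(C)C)C(I)=CO1 | intermediate
7 | Cr(CO)6, chromium hexacarbonyl | O=C=[Cr](=C=O)(=C=O)(=C=O)(=C=O)=C=O | starting material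
8 | rac-[4-(tert-butyldimethylsilyloxy)-2,2-dimethyl-3,4-dihydro-2H-pyran-5-yl]lithium (vinyllithium) | [Li]C1=COC(C)(C)CC1O[Si](C)(C)C(C)(C)C | intermediate
9 | lithium pentacarbonyl{[4-(tert-butyldimethylsilyloxy)-2,2-dimethyl-3,4-dihydro-2H-pyran-5-yl]oxidomethylidene}chromate (lithium acylchromate, racemic) | [Li+].[O-]C(C1=COC(C)(C)CC1O[Si](C)(C)C(C)(C)C)=[Cr](=C=O)(=C=O)(=C=O)(=C=O)=C=O | intermediate
10 | tetramethylammonium pentacarbonyl{[4-(tert-butyldimethylsilyloxy)-2,2-dimethyl-3,4-dihydro-2H-pyran-5-yl]oxidomethylidene}chromate (racemic) | C[N+](C)(C)C.[O-]C(C1=COC(C)(C)CC1O[Si](C)(C)C(C)(C)C)=[Cr](=C=O)(=C=O)(=C=O)(=C=O)=C=O | intermediate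
11 | methyl 2,4,6-trihydroxybenzoate | COC(=O)c1c(O)cc(O)cc1O | starting material
12 | methyl 2-hydroxy-4,6-bis(methoxymethoxy)benzoate | COC(=O)c1c(O)cc(OCOC)cc1OCOC | intermediate
13 | methyl 2,4-bis(methoxymethoxy)-6-[(2-methylbut-3-yn-2-yl)oxy]benzoate | COC(=O)c1c(OC(C)(C)C#C)cc(OCOC)cc1OCOC | intermediate
14 | methyl 2,4-bis(methoxymethoxy)-6-[(2-methylbut-3-en-2-yl)oxy]benzoate | COC(=O)c1c(OC(C)(C)C=C)cc(OCOC)cc1OCOC | intermediate
15 | methyl 2-hydroxy-4,6-bis(methoxymethoxy)-3-(3-methylbut-2-en-1-yl)benzoate | COC(=O)c1c(O)c(CC=C(C)C)c(OCOC)cc1OCOC | intermediate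
16 | trichloroethylene | ClC=C(Cl)Cl | starting material
17 | methyl 2-{[(E)-1,2-dichloroethenyl]oxy}-4,6-bis(methoxymethoxy)-3-(3-methylbut-2-en-1-yl)benzoate | COC(=O)c1c(O/C(Cl)=C\Cl)c(CC=C(C)C)c(OCOC)cc1OCOC | intermediate
18 | 2-{[(E)-1,2-dichloroethenyl]oxy}-4,6-bis(methoxymethoxy)-3-(3-methylbut-2-en-1-yl)benzoic acid | OC(=O)c1c(O/C(Cl)=C\Cl)c(CC=C(C)C)c(OCOC)cc1OCOC | intermediate
19 | lithium 2-[(lithioethynyl)oxy]-4,6-bis(methoxymethoxy)-3-(3-methylbut-2-en-1-yl)benzoate (dilithio species) | [Li+].[O-]C(=O)c1c(OC#C[Li])c(CC=C(C)C)c(OCOC)cc1OCOC | intermediate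
20 | lithium 4,6-bis(methoxymethoxy)-3-(3-methylbut-2-en-1-yl)-2-[(5-methylhex-4-en-1-yn-1-yl)oxy]benzoate | [Li+].[O-]C(=O)c1c(OC#CCC=C(C)C)c(CC=C(C)C)c(OCOC)cc1OCOC | intermediate
21 | prop-2-en-1-yl 4,6-bis(methoxymethoxy)-3-(3-methylbut-2-en-1-yl)-2-[(5-methylhex-4-en-1-yn-1-yl)oxy]benzoate | C=CCOC(=O)c1c(OC#CCC=C(C)C)c(CC=C(C)C)c(OCOC)cc1OCOC | intermediate
22 | potassium 4,6-bis(methoxymethoxy)-3-(3-methylbut-2-en-1-yl)-2-[(5-methylhex-4-en-1-yn-1-yl)oxy]benzoate | [K+].[O-]C(=O)c1c(OC#CCC=C(C)C)c(CC=C(C)C)c(OCOC)cc1OCOC | intermediate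
23 | 4,6-bis(methoxymethoxy)-3-(3-methylbut-2-en-1-yl)-2-[(5-methylhex-4-en-1-yn-1-yl)oxy]benzoyl chloride | ClC(=O)c1c(OC#CCC=C(C)C)c(CC=C(C)C)c(OCOC)cc1OCOC | intermediate
24 | pentacarbonylchromium carbene complex whose carbene carbon bears the rac-4-(tert-butyldimethylsilyloxy)-2,2-dimethyl-3,4-dihydro-2H-pyran-5-yl group and the 4,6-bis(methoxymethoxy)-3-prenyl-2-(5-methylhex-4-en-1-ynyloxy)benzoyloxy group | O=C=[Cr](=C=O)(=C=O)(=C=O)(=C=O)=C(OC(=O)c1c(OCOC)cc(OCOC)c(CC=C(C)C)c1OC#CCC=C(C)C)C1=COC(C)(C)CC1O[Si](C)(C)C(C)(C)C | intermediate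
25 | tricarbonylchromium complex of 26, ring A η6-bound (written as its two parts) | CC(C)=CCc1c(O)c2c(c3c1Oc1c(CC=C(C)C)c(OCOC)cc(OCOC)c1C(=O)O3)C(O[Si](C)(C)C(C)(C)C)CC(C)(C)O2.O=C=[Cr](=C=O)=C=O | intermediate
26 | rac-4-(tert-butyldimethylsilyloxy)chroman depsidone: ring A is an 8-hydroxy-2,2-dimethyl-7-prenylchroman with silyloxy at C4, its C5 oxygen is the lactone ester oxygen and its C6 oxygen the diaryl ether oxygen; ring B is the 3-prenyl-4,6-bis(methoxymethoxy)benzoyl unit with the ether oxygen on C2 | CC(C)=CCc1c(O)c2c(c3c1Oc1c(CC=C(C)C)c(OCOC)cc(OCOC)c1C(=O)O3)C(O[Si](C)(C)C(C)(C)C)CC(C)(C)O2 | intermediate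
27 | rac-4-hydroxychroman depsidone (26 with free C4 hydroxyl) | CC(C)=CCc1c(O)c2c(c3c1Oc1c(CC=C(C)C)c(OCOC)cc(OCOC)c1C(=O)O3)C(O)CC(C)(C)O2 | intermediate
28 | target depsidone: 2,2-dimethyl-2H-chromene ring A/D with 8-hydroxy and 7-prenyl, fused through C5–O–C(=O) and C6–O to a 4,6-dihydroxy-3-prenylbenzoyl ring B | CC(C)=CCc1c(O)c2c(c3c1Oc1c(CC=C(C)C)c(O)cc(O)c1C(=O)O3)C=CC(C)(C)O2 | target

**Totals**

Total step count: 17. Longest linear sequence: 12 steps (steps 6 to 17, from methyl 2,4,6-trihydroxybenzoate 11); the chromium branch (steps 1 to 5) joins at step 15.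

**Steps most likely to fail**

1. Step 15 (proposed new method).
   - What may go wrong: the acyloxycarbene complex may fragment thermally before a CO ligand leaves. The electron-rich distal carbon of the ynol ether may attack the electrophilic carbene carbon directly, which gives insertion in the wrong sense and a vinylcarbene that cannot cyclise. Chains may also couple intermolecularly.
   - Fallback (the same two rings built stepwise by known reactions): it sets out from salt 10 and phenol 15 and comes back at 26. Salt 10 is O-methylated (MeOTf, CH2Cl2, 0 °C) to the methoxy(alkenyl)carbene complex F1. 5-Methylhex-4-en-1-yne F2 is made from prenyl bromide and ethynylmagnesium bromide (CuCl cat., THF). F1 and F2 undergo the ordinary intermolecular Dötz benzannulation (THF, 50 °C), in which a terminal alkyne places its substituent next to the CO-derived carbon; oxidative work-up with (NH4)2Ce(NO3)6 gives rac-4-(tert-butyldimethylsilyloxy)-2,2-dimethyl-7-prenylchroman-5,8-dione F3. The potassium phenoxide of 15 adds to C6, the only unsubstituted quinone carbon (K2CO3, DMF, argon; Na2S2O4 in the work-up), to give the aryloxyhydroquinone methyl ester F4. Saponification (LiOH, degassed THF/H2O) gives the aryloxyhydroquinone acid F5. Carbodiimide lactonisation (DCC, DMAP, CH2Cl2, high dilution) onto the hydroquinone hydroxyl beside the ether oxygen, the only one within reach, closes the seven-membered ring to 26.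

2. Step 12.
   - What may go wrong: butyllithium may add to the lithium carboxylate or metalate the ring position between the two methoxymethoxy groups, and the two alkylations may not stay apart (allyl on carbon, prenyl on oxygen).
   - Fallback (ynol ether by copper-mediated coupling and dehydrobromination, with no organolithium near the carboxyl group): it sets out from 15 and comes back at 22. 4-Methylpent-3-en-1-ol is oxidised (Swern) to 4-methylpent-3-enal F6, which gives 1,1-dibromo-5-methylhexa-1,4-diene F7 with CBr4/PPh3 (first stage of the Corey–Fuchs reaction). Phenol 15 is coupled with F7 (CuI, copper monoiodide, with a diamine ligand, Cs2CO3, toluene, 90 °C) at the C–Br bond trans to the chain, which should give the (Z)-1-bromoenol ether F8. Anti elimination of HBr with KOt-Bu (1,4-dioxane, rt) gives the methyl ester ynol ether F9. The methyl ester is cleaved at the methyl carbon with KOSiMe3 (THF), which gives potassium salt 22 directly.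

3. Step 5.
   - What may go wrong: in vinyllithium 8 the C–Li bond is anti-periplanar to the ring C–O bond, so it may ring-open by β-elimination to an alkynyl alkoxide before it adds to Cr(CO)6.
   - Fallback (the acyl group delivered as an electrophile to a chromium dianion): it sets out from iodide 6 and Cr(CO)6 7 and comes back at 10. Palladium-catalysed methoxycarbonylation of 6 (Pd(OAc)2, PPh3, CO 1 atm, MeOH, Et3N) gives the methyl ester F10. LiOH gives the lithium carboxylate F11, which with oxalyl chloride gives the acid chloride F12. Cr(CO)6 is reduced with KC8 (THF) to K2Cr(CO)5 F13, which is acylated by F12 at −78 °C to the potassium acylchromate F14. Cation exchange with Me4NBr gives 10.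

**Further compounds**

F1 | step 15 | pentacarbonyl{methoxy[rac-4-(tert-butyldimethylsilyloxy)-2,2-dimethyl-3,4-dihydro-2H-pyran-5-yl]methylidene}chromium | O=C=[Cr](=C=O)(=C=O)(=C=O)(=C=O)=C(OC)C1=COC(C)(C)CC1O[Si](C)(C)C(C)(C)C
F2 | step 15 | 5-methylhex-4-en-1-yne | C#CCC=C(C)C
F3 | step 15 | rac-4-(tert-butyldimethylsilyloxy)-2,2-dimethyl-7-(3-methylbut-2-en-1-yl)chroman-5,8-dione | O=C1C=C(CC=C(C)C)C(=O)C2=C1C(O[Si](C)(C)C(C)(C)C)CC(C)(C)O2
F4 | step 15 | aryloxyhydroquinone methyl ester (ring B phenol oxygen of 15 bonded to C6 of the 5,8-dihydroxychroman from F3) | CC(C)=CCc1c(O)c2c(c(O)c1Oc1c(CC=C(C)C)c(OCOC)cc(OCOC)c1C(=O)OC)C(O[Si](C)(C)C(C)(C)C)CC(C)(C)O2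
F5 | step 15 | aryloxyhydroquinone acid (F4 with free carboxyl group) | CC(C)=CCc1c(O)c2c(c(O)c1Oc1c(CC=C(C)C)c(OCOC)cc(OCOC)c1C(=O)O)C(O[Si](C)(C)C(C)(C)C)CC(C)(C)O2
F6 | step 12 | 4-methylpent-3-enal | CC(C)=CCC=O
F7 | step 12 | 1,1-dibromo-5-methylhexa-1,4-diene | BrC(Br)=CCC=C(C)C
F8 | step 12 | methyl 2-{[(Z)-1-bromo-5-methylhexa-1,4-dien-1-yl]oxy}-4,6-bis(methoxymethoxy)-3-(3-methylbut-2-en-1-yl)benzoate | COC(=O)c1c(O/C(Br)=C/CC=C(C)C)c(CC=C(C)C)c(OCOC)cc1OCOC
F9 | step 12 | methyl 4,6-bis(methoxymethoxy)-3-(3-methylbut-2-en-1-yl)-2-[(5-methylhex-4-en-1-yn-1-yl)oxy]benzoate | COC(=O)c1c(OC#CCC=C(C)C)c(CC=C(C)C)c(OCOC)cc1OCOC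
F10 | step 5 | methyl rac-4-(tert-butyldimethylsilyloxy)-2,2-dimethyl-3,4-dihydro-2H-pyran-5-carboxylate | COC(=O)C1=COC(C)(C)CC1O[Si](C)(C)C(C)(C)C
F11 | step 5 | lithium rac-4-(tert-butyldimethylsilyloxy)-2,2-dimethyl-3,4-dihydro-2H-pyran-5-carboxylate | [Li+].[O-]C(=O)C1=COC(C)(C)CC1O[Si](C)(C)C(C)(C)C
F12 | step 5 | rac-4-(tert-butyldimethylsilyloxy)-2,2-dimethyl-3,4-dihydro-2H-pyran-5-carbonyl chloride | ClC(=O)C1=COC(C)(C)CC1O[Si](C)(C)C(C)(C)C
F13 | step 5 | K2Cr(CO)5, dipotassium pentacarbonylchromate | [K+].[K+].O=C=[Cr-2](=C=O)(=C=O)(=C=O)=C=O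
F14 | step 5 | potassium acylchromate (potassium analogue of 9) | [K+].[O-]C(C1=COC(C)(C)CC1O[Si](C)(C)C(C)(C)C)=[Cr](=C=O)(=C=O)(=C=O)(=C=O)=C=O
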